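**Early times.** In the summer run intermediate stands above product from the first reading: at 10.0 min you read 5.5% intermediate against 0.7% product.

| setting | summer | winter | noon | west | south-west | north-west | north |
|---|---|---|---|---|---|---|---|
| substrate | 0.20 M | 0.20 M | 0.20 M | 0.20 M | 0.20 M | 0.20 M | 0.20 M (fed, over 80.0 min) |
| reagent | 1.1 equiv | 0.55 equiv | 0.83 equiv | 1.10 equiv | 1.10 equiv | 1.10 equiv (fed, over 80.0 min) | 1.10 equiv |
| remark | run made earlier | run made earlier | run made earlier | a single well-mixed tank run continuously and read at steady state, 80 min in it on average | a closed flask charged with all of it at once and left for 80 min | all but reagent at the start; reagent goes in evenly over 80.0 min, the run ends at 80 min | a stirred flask in which substrate is dosed at a steady rate over 80.0 min without added volume, worked up at 80 min |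
| time |  |  |  |  | 80 min | 80 min | 80 min |

- summer (time / min: intermediate / %, product / %, substrate / %): 10.0: 5.5, 0.7, 93.8; 20.0: 11.8, 1.3, 88.2; 30.0: 15.8, 1.4, 83.1; 40.0: 18.7, 2.5, 79.1; 50.0: 22.9, 3.7, 73.8
- winter (time / min: intermediate / %, product / %, substrate / %): 8.00: 2.9, 0.6, 97.6; 15.0: 5.3, 0.3, 95.1; 25.0: 6.9, 0.7, 92.4; 50.0: 11.2, 1.0, 86.5; 90.0: 16.9, 4.9, 80.0
- noon (time / min: intermediate / %, product / %, substrate / %): 8.00: 3.8, 0.1, 96.5; 25.0: 10.2, 0.7, 89.0; 40.0: 15.4, 1.7, 84.4; 60.0: 19.2, 3.6, 77.7; 90.0: 23.2, 8.1, 69.6

(standard deviation of a reading: 0.5 percentage points)

- what is said of product includes idle adduct
- the stated concentrations are those of everything mixed, before any reaction; amounts are the same in each set-up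
- steps that have been proposed: intermediate -> product; substrate + reagent -> intermediate; reagent + product <-> idle adduct
- the feed brings no volume worth counting
- the earlier runs were made in a closed, stirred flask

1. the set-up with the highest amount of intermediate at the outlet or at the end, in percent of the substrate put in ("none" if the first two lie within 2 percentage points) (west / south-west / north-west / north / none)
2. amount of intermediate at the outlet or at the end, in percent of the substrate put in, west
3. amount of intermediate at the outlet or at the end, in percent of the substrate put in, south-west
4. amount of intermediate at the outlet or at the end, in percent of the substrate put in, north-west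
5. amount of intermediate at the outlet or at the end, in percent of the substrate put in, north

**Counting turnovers.** Count turnovers, the Damköhler number: time in the flask divided by the making time, in which a nearly equal charge falls to half. In a closed flask with nearly equal charges, the fraction of substrate left is then one over one plus the turnovers. The last summer reading gives a making time of 141 min, so 80 min is 0.568 turnovers.

**The ladder.** Next comes the run, 80 min, then making, 141 min, then loss: product over the time-integral of intermediate in the noon run reads 162 min. The run is shorter than either, so less than one turnover passes in it.

**My reckoning.** By this count, south-west keeps 63.8% as substrate. What was made has lived about half the run, so 78.1% survives, giving 28.3% intermediate. The west tank, with 80 min in it on average, works at its outlet fractions throughout, which by the same count leaves 71.2% substrate and 19.3% intermediate. In north-west and north, the dosed charge arrives gradually, so I count half the turnovers and an age of about a third of the run: 18.8%. On my count south-west leads.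

**The forecast.** It gives 19.4% for west, 27.5% for south-west, 17.8% for north-west and 17.6% for north, and names south-west: “The batch flask wins clearly.” My dosed figure stands above both of its dosed figures, but south-west leads in both reckonings.

**The flask.** West gives 19.7%, south-west 28.0%, north-west 17.9% and north 17.8%, so the best is south-west.

    intermediate → product (k = 8.70 × 10⁻⁵ s⁻¹)
    substrate + reagent → intermediate (k = 5.10 × 10⁻⁴ M⁻¹ s⁻¹)
    reagent + product ⇌ idle adduct, settled at all times (K = 3.20 M⁻¹)

**Neighbour flask.** South-west ends with 64.7% substrate, where the count said 63.8%. The neighbour flask is south-west with 0.80 M of substrate, at the same equivalents and time. Its turnovers grow by a factor of 4.00 to 2.27, which leaves 30.6% substrate; with the same survival that makes 54.2% intermediate. That neighbour flask ends with 31.4% substrate and 51.8% intermediate.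

Readings and results stem from a simulated flask for an exercise; the scatter is artificial.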